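## The problem

The target is a briarane diterpenoid, and its skeleton locants are used throughout. A cyclohexene (ring C: C1, C10, C11=C12, C13, C14; methyl C20 on C11) is trans-fused through C1–C10 to a ten-membered carbocycle (C1 to C10). C1 is quaternary (methyl C15), C5 carries the acetoxymethyl carbon C16, and a γ-lactone (C7–O–C19(=O)–C17(CH3 = C18)–C8) is fused across C7–C8.

Eight stereocentres must be set (1S, 2S, 7S, 8S, 9S, 10S, 14S, 17R). C7, C8 and C9 are contiguous and oxygenated, and C8 is a tertiary carbinol. Ring C can be built first with C1 and C14 fixed. A temporary oxygen at C12 can then pass its configuration to C10, and the C17 centre, taken from the chiral pool, can steer C8 and C7.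

The ten-membered ring is the central difficulty, because direct closure pays in entropy and transannular strain. The four acetates do not survive organolithium or hydride reagents and must be carried as silyl ethers until the end. The β-hydroxy lactone is prone to dehydration and retro-aldol cleavage, C17 becomes epimerisable once C19 is a carbonyl, and the dienyl carbinol stage is acid-labile.

The feature that opens the route is the C9 oxygen on a carbon bonded to C10, with the C11=C12 olefin adjacent. This is a homoallylic alcohol, the product pattern of a [2,3]-Wittig shift of a C9–O–C12 allyl ether held in a thirteen-membered ring. After that shift C7=C8 is a trans olefin inside the ring. The C8 and C9 oxygens of the target are threo (trans on the ring), and this decides how the last two oxygens must be delivered.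

## Retrosynthesis

**Acetates.** The C2, C14 and C16 acetates of 46 are cut first, giving triol 45 and its silyl-protected form 44. Silyl ethers are the only oxygen protection that tolerates the organolithium steps upstream, so three acetylations are left to the last step.

**Lactone and the C7/C8 oxygens.** In 44 the C7–O(lactone) bond is cut and the C8 hydroxyl is traced, together with it, to one epoxide: 44 comes from epoxy acid 43, and that from epoxy alcohol 42. The target pattern is an anti addition across the (E)-C7=C8 olefin of 41, with oxygen at C8 from one face and the carboxylate at C7 from the other. A free C9 hydroxyl would direct a vanadium peroxide erythro, because C8 carries the geminal C17 branch, and that is the wrong face for the threo C8/C9 pattern. The C9 oxygen is therefore acetylated first (39 to 40), and delivery is given to the homoallylic C19 hydroxyl of 41, where A(1,3) strain at C17 selects the face. The forward steps must achieve face-selective epoxidation, a mild oxidation to the acid, and opening at the allylic C7 with inversion.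

**Ten-membered ring (key step).** In 39 the C9–C10 bond is cut and the C9 oxygen is rejoined to C12, with the olefin moved back to C10=C11. This gives the thirteen-membered ether 38. The alternative cuts within the ten-membered ring all require a medium-ring C–C closure. This one replaces it with a concerted contraction that also sets C9 and C10. The precursor is simpler by one C–C bond and two stereocentres, and it contains only silyl ethers.

**Ether ring.** 38 is opened at the C9–O bond to chloro alcohol 37, which comes from diol 35. The cut is made at the primary allylic carbon, not at C12, because SN2 at C9 is clean, whereas substitution at the secondary allylic C12 would scramble its configuration. The forward reaction is a high-dilution Williamson closure.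

**C2–C3 bond.** 35 (via 34, 33, 32 and 31) is cut between C2 and C3 into aldehyde 13 and iodide 29 (used as alkyllithium 30). C2 is the former carboxyl carbon of the arene, so no extra carbon has to be added to ring C. The addition itself need not be selective, because C2 is reset by oxidation to ketone 32 and a reagent-controlled reduction to 33.

**Ring C.** Aldehyde 13 goes back through 12, 11, 10, 9, 8, 7 and 6 to benzamide 4, made from acid 1 and amine 2. Birch reduction–alkylation sets the quaternary C1 and leaves the C14 carbonyl and the C10=C11 olefin in place. C14 and C12 are then set by two oxazaborolidine reductions, the second after allylic oxidation at C12.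

**C5=C6 olefin.** Iodide 29 comes from alcohol 28, which is cut at C3–C4 by a Wittig–Still [2,3] shift to stannylmethyl ether 26. That comes from dienol 25, the adduct of enal 21 and the vinyllithium 24 from bromide 23 (from 2-bromoprop-2-en-1-ol 22). A Horner–Wadsworth–Emmons route would need more redox and protecting steps. The [2,3] shift delivers the required geometry (C4 cis to C7) and the C3 hydroxyl in one step.

**C7=C8 olefin and C17.** Enal 21 goes back through 20, 19 and 18 to (E)-enol triflate 17 of β-keto ester 16, which is made from silylated Roche ester 15 (from 14). A carbometalation of a Roche-derived alkyne would put C9 cis to C6, which is the wrong geometry. The triflate route fixes C9 trans to C6 and keeps C17 untouched.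

## Roads not taken

**Alternative 1:** The cut is at C6–C7, together with the lactone C–O bond. In the forward direction a C6 vinyl iodide adds to a C7 aldehyde under NiCl2/CrCl2 with cathodic regeneration of divalent chromium, and the C7 alkoxide closes onto a C19 ester to give A1, the C8 triethylsilyl ether of 46.
- Merits: the ring and the lactone form together, the acetates are already in place, and only one deprotection follows. In step count after ring closure this road is clearly better than the chosen one.
- Weak points: the ten-membered ring is closed by C–C bond formation at a neopentyl, α-oxygenated aldehyde under high dilution. C7 is created in that closure with no reliable facial control. The open-chain substrate must already hold the C8 tertiary carbinol between C9 and C17, which is the hardest acyclic stereotriad of the molecule.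
- Comparison: the chosen plan sets against the shorter endgame a ring formation split into an SN2 etherification and a concerted shift, and chirality transfer to C10.

**Alternative 2:** The ten-membered ring is hidden as two six-membered rings sharing a tetrasubstituted C2=C7 olefin. Ozonolysis cuts that olefin and gives dione A2.
- Merits: no macrocyclisation at all, and the trans ring fusion is set in rigid six-ring chemistry. For making the ring this is the safest of the four roads.
- Weak points: ozone must choose the tetrasubstituted olefin over two trisubstituted ones. A2 lacks the C16 oxygen, the C8 oxygen and the whole C17–C19 unit. Both ketones need stereoselective reduction, and a 2,7-dione in a ten-membered ring invites transannular aldol reaction.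
- Comparison: the chosen plan brings every carbon and the C9/C10 centres into the ring-forming step, and so avoids the long functionalisation that A2 would need.

**Alternative 3:** The cut is the C3–C4 bond, with C6 rejoined to oxygen. On heating, a 2-methylene-8-vinyl oxocane undergoes a Claisen shift to give ketone A3 with the C5=C6 olefin.
- Merits: a concerted ring expansion, and the C7 and C8 oxygens are already present as an acetonide. This removes the late facial problem at C7=C8, which is the weakest part of the chosen plan, and in that respect this road is better.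
- Weak points: a heavily substituted eight-membered lactone must first be closed and methylenated next to the quaternary C1. The rearrangement must deliver the ring-cis C5=C6 geometry. The C2 ketone of A3 still needs a selective reduction.
- Comparison: the chosen plan offers a precursor made by simple etherification and a shift whose stereochemical course at C10 is fixed by the mechanism.

Key step: step 29

Assumption: the (S)-configured methoxymethylpyrrolidine amide is taken to direct methylation of the Birch enolate so that C1 is R in 5 and 6; if the sense is the opposite, the equally available (R)-amine is used and nothing else changes.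

Abbreviations in names: TBS = tert-butyldimethylsilyl, TES = triethylsilyl, TIPS = tri(propan-2-yl)silyl. Skeleton locants C1–C20 are those defined in the first section.

Step 1
Reactants: 1 2-methoxy-5-methylbenzoic acid; 2 (S)-2-(methoxymethyl)pyrrolidine
Product: 4 [(2S)-2-(methoxymethyl)pyrrolidin-1-yl](2-methoxy-5-methylphenyl)methanone, via acid chloride 3 (not isolated)
Conditions: (COCl)2, cat. DMF, CH2Cl2, 0 °C to rt; then 2, Et3N, CH2Cl2, 0 °C
Reagents that add atoms: none
Why: Acid chloride formation and N-acylation; the amide activates the arene for Birch reduction and is the controlling element for C1.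

Step 2
Reactants: 4 benzamide
Product: 6 [(1R)-1,3-dimethyl-6-oxocyclohex-2-en-1-yl][(2S)-2-(methoxymethyl)pyrrolidin-1-yl]methanone, via enol ether 5 (not isolated)
Conditions: K, NH3–THF, t-BuOH (1 equiv), −78 °C; MeI, −78 °C; then 1 M HCl, MeOH, rt
Reagents that add atoms: iodomethane, CI; water, O
Why: Birch reduction–alkylation gives the amide enolate, which should be methylated on the face left open by the potassium-chelated methoxymethyl arm, setting quaternary C1. Acid then hydrolyses only the enol ether to the C14 ketone, and the C10=C11 olefin cannot move into conjugation past the quaternary carbon.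

Step 3
Reactants: 6 keto amide
Product: 7 [(1R,6S)-6-hydroxy-1,3-dimethylcyclohex-2-en-1-yl][(2S)-2-(methoxymethyl)pyrrolidin-1-yl]methanone
Conditions: (R)-2-methyl-CBS-oxazaborolidine (20 mol%), BH3·SMe2, THF, −20 °C
Reagents that add atoms: none
Why: Corey–Bakshi–Shibata reduction under reagent control, with quaternary C1 as the large group and C13H2 as the small one, so the (R)-catalyst should give the (S)-carbinol at C14 (hydroxyl cis to the carboxamide). Steric approach anti to the bulky amide favours the same sense.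

Step 4
Reactants: 7 hydroxy amide
Product: 8 C14 TBS ether of 7
Conditions: TBSOTf, 2,6-lutidine, CH2Cl2, 0 °C
Reagents that add atoms: tert-butyldimethylsilyl triflate, CC(C)(C)[Si](C)(C)OS(=O)(=O)C(F)(F)F
Why: Silylation of a hindered secondary alcohol with the silyl triflate; this ether stays on C14 until step 34.

Step 5
Reactants: 8 silyl ether
Product: 9 [(1R,6S)-6-(TBSO)-1,3-dimethyl-4-oxocyclohex-2-en-1-yl][(2S)-2-(methoxymethyl)pyrrolidin-1-yl]methanone
Conditions: dirhodium tetracaprolactamate Rh2(cap)4 (1 mol%), t-BuOOH (70% aq.), 1,2-dichloroethane, 40 °C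
Reagents that add atoms: tert-butyl hydroperoxide, CC(C)(C)OO
Why: Rhodium-catalysed allylic oxidation (hydrogen abstraction by the peroxyl radical, then collapse of the allylic peroxide). C12 is the only ring allylic CH2 because C1 is quaternary, and the C20 methyl reacts more slowly, so the C12 enone is expected.

Step 6
Reactants: 9 enone
Product: 10 [(1R,4S,6S)-6-(TBSO)-4-hydroxy-1,3-dimethylcyclohex-2-en-1-yl][(2S)-2-(methoxymethyl)pyrrolidin-1-yl]methanone
Conditions: (R)-2-methyl-CBS-oxazaborolidine (0.5 equiv), catecholborane, toluene, −78 °C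
Reagents that add atoms: none
Why: Corey–Bakshi–Shibata 1,2-reduction of a 2-methyl enone, with the olefinic carbon C11 as the large group, so the (R)-catalyst should give the (12S)-allylic alcohol, trans to the C14 silyl ether. This is the configuration from which C10 is later derived.

Step 7
Reactants: 10 allylic alcohol
Product: 11 C12 TES ether of 10
Conditions: TESCl, imidazole, CH2Cl2, 0 °C
Reagents that add atoms: chlorotriethylsilane, CC[Si](Cl)(CC)CC
Why: Silylation; the labile TES group marks the oxygen that will be freed for ether formation.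

Step 8
Reactants: 11 bis-silyl amide
Product: 12 [(1S,4S,6S)-6-(TBSO)-1,3-dimethyl-4-(TESO)cyclohex-2-en-1-yl]methanol
Conditions: LiNH2BH3 (from BH3·NH3 and LiN(i-Pr)2), THF, 0 °C to rt
Reagents that add atoms: none
Why: Lithium amidotrihydroborate reduces hindered tertiary amides to primary alcohols with C–N cleavage, which also releases the auxiliary; silyl ethers and the trisubstituted olefin are inert.

Step 9
Reactants: 12 neopentyl alcohol
Product: 13 (1R,4S,6S)-6-(TBSO)-1,3-dimethyl-4-(TESO)cyclohex-2-ene-1-carbaldehyde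
Conditions: Dess–Martin periodinane, NaHCO3, CH2Cl2, 0 °C
Reagents that add atoms: none
Why: Dess–Martin oxidation; the aldehyde (C2) has no α-hydrogen and cannot enolise or epimerise.

Step 10
Reactants: 14 methyl (S)-3-hydroxy-2-methylpropanoate
Product: 15 methyl (2S)-3-(TBSO)-2-methylpropanoate
Conditions: TBSCl, imidazole, CH2Cl2, rt
Reagents that add atoms: tert-butyldimethylsilyl chloride, CC(C)(C)[Si](C)(C)Cl
Why: Silylation of the primary alcohol, which becomes C19; the stereocentre is C17.

Step 11
Reactants: 15 silylated ester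
Product: 16 methyl (4S)-5-(TBSO)-4-methyl-3-oxopentanoate
Conditions: LiN(i-Pr)2, MeOAc (3 equiv), THF, −78 °C; then 15, −78 to −40 °C
Reagents that add atoms: methyl acetate, CC(=O)OC
Why: Crossed Claisen condensation adds C7 and C6. The β-keto ester is deprotonated at once between its carbonyls, which protects the C17 centre from epimerisation.

Step 12
Reactants: 16 β-keto ester
Product: 17 methyl (2E,4S)-5-(TBSO)-4-methyl-3-[(trifluoromethanesulfonyl)oxy]pent-2-enoate
Conditions: Tf2O, aq. Me4NOH, hexanes, 5 °C
Reagents that add atoms: triflic anhydride, O=S(=O)(OS(=O)(=O)C(F)(F)F)C(F)(F)F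
Why: O-Triflation of the non-chelated ammonium enolate should give the (E)-enol triflate (triflate trans to the ester), which places C17 and C6 cis across the future C7=C8 bond.

Step 13
Reactants: 17 enol triflate
Product: 18 methyl (2E,4R)-5-(TBSO)-3-(hydroxymethyl)-4-methylpent-2-enoate
Conditions: Bu3SnCH2OH, Pd(PPh3)4 (5 mol%), LiCl, 1,4-dioxane, 90 °C
Reagents that add atoms: (tributylstannyl)methanol, OC[Sn](CCCC)(CCCC)CCCC
Why: Stille coupling with retention of olefin geometry installs C9 as a hydroxymethyl group trans to the ester, so butenolide formation is not possible.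

Step 14
Reactants: 18 hydroxy ester
Product: 19 methyl (2E,4R)-5-(TBSO)-4-methyl-3-[(TESO)methyl]pent-2-enoate
Conditions: TESCl, imidazole, CH2Cl2, 0 °C
Reagents that add atoms: chlorotriethylsilane, CC[Si](Cl)(CC)CC
Why: Silylation; the same labile group as on C12, so that both ether oxygens are released together in step 26.

Step 15
Reactants: 19 enoate
Product: 20 (2E,4R)-5-(TBSO)-4-methyl-3-[(TESO)methyl]pent-2-en-1-ol
Conditions: i-Bu2AlH, CH2Cl2, −78 °C
Reagents that add atoms: none
Why: 1,2-Reduction of the enoate by the aluminium hydride to the allylic alcohol without change of olefin geometry.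

Step 16
Reactants: 20 allylic alcohol
Product: 21 (2E,4R)-5-(TBSO)-4-methyl-3-[(TESO)methyl]pent-2-enal
Conditions: MnO2, CH2Cl2, rt
Reagents that add atoms: none
Why: Allylic oxidation on the surface of MnO2 under neutral conditions, which should preserve the olefin geometry of the enal (C6 aldehyde).

Step 17
Reactants: 22 2-bromoprop-2-en-1-ol
Product: 23 [(2-bromoprop-2-en-1-yl)oxy]tri(propan-2-yl)silane
Conditions: TIPSCl, imidazole, DMF, rt
Reagents that add atoms: chlorotri(propan-2-yl)silane, CC(C)[Si](Cl)(C(C)C)C(C)C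
Why: Silylation; the bulky TIPS group resists oxygen-to-carbon silyl shift in the vinyllithium and later shields the C16 hydrogens from lithiation.

Step 18
Reactants: 23 vinyl bromide; 21 enal
Product: 25 (4E,6R)-7-(TBSO)-6-methyl-5-[(TESO)methyl]-2-[(TIPSO)methyl]hepta-1,4-dien-3-ol (both C3 epimers), via vinyllithium 24 (not isolated)
Conditions: t-BuLi (2 equiv), Et2O, −78 °C; then 21, −78 °C
Reagents that add atoms: none
Why: Bromine–lithium exchange and 1,2-addition of the vinyllithium to the enal form the C5–C6 bond; the configuration of the new carbinol does not matter because it is erased in step 20.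

Step 19
Reactants: 25 dienol
Product: 26 tributylstannylmethyl ether of 25
Conditions: KH, THF, 0 °C; Bu3SnCH2I, rt
Reagents that add atoms: tributyl(iodomethyl)stannane, CCCC[Sn](CCCC)(CCCC)CI
Why: Williamson O-alkylation of the potassium alkoxide with the iodomethylstannane.

Step 20
Reactants: 26 stannylmethyl ether
Product: 28 (3E,5E,7R)-8-(TBSO)-7-methyl-6-[(TESO)methyl]-3-[(TIPSO)methyl]octa-3,5-dien-1-ol, via lithiomethyl ether 27 (not isolated)
Conditions: n-BuLi, THF, −78 °C
Reagents that add atoms: none
Why: Wittig–Still [2,3]-sigmatropic rearrangement: tin–lithium exchange gives the α-alkoxymethyllithium, which bonds to the terminal CH2 (C4) as the C6–O bond breaks. The transition state with the C7 substituent pseudoaxial avoids A(1,2) strain with the C5 CH2OTIPS group, so the C5=C6 olefin should form with C4 and C7 cis. The unhindered 1,1-disubstituted olefin reacts in preference to the fully substituted C8 terminus.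

Step 21
Reactants: 28 homoallylic alcohol
Product: 29 (3E,5E,7R)-8-(TBSO)-1-iodo-7-methyl-6-[(TESO)methyl]-3-[(TIPSO)methyl]octa-3,5-diene
Conditions: I2, PPh3, imidazole, CH2Cl2, 0 °C
Reagents that add atoms: iodine, II
Why: Appel-type iodination of the primary alcohol under buffered conditions that leave the allylic silyl ethers intact.

Step 22
Reactants: 29 iodide; 13 aldehyde
Product: 31 C2 carbinol (both C2 epimers) joining ring C to the dienyl chain, via alkyllithium 30 (not isolated)
Conditions: t-BuLi (2.1 equiv), Et2O–pentane, −78 °C; then 13, −78 to −40 °C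
Reagents that add atoms: none
Why: Iodine–lithium exchange and addition of the primary alkyllithium to the non-enolisable aldehyde form the C2–C3 bond. The C2 configuration is not controlled here because steps 23 and 24 reset it. Low temperature in a non-polar medium should keep the homoallyllithium from closing onto the diene.

Step 23
Reactants: 31 carbinol mixture
Product: 32 C2 ketone
Conditions: Dess–Martin periodinane, NaHCO3, CH2Cl2, rt
Reagents that add atoms: none
Why: Dess–Martin oxidation converts both epimers into one ketone.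

Step 24
Reactants: 32 ketone
Product: 33 (2S)-alcohol
Conditions: (R)-2-methyl-CBS-oxazaborolidine (1.2 equiv), BH3·SMe2 (1.2 equiv, premixed), CH2Cl2, −20 °C
Reagents that add atoms: none
Why: Corey–Bakshi–Shibata reduction with quaternary C1 as the large and C3H2 as the small group, so the (R)-catalyst should give the (2S)-carbinol. The preformed catalyst–borane complex leaves no free borane to hydroborate the olefins.

Step 25
Reactants: 33 alcohol
Product: 34 C2 TBS ether of 33
Conditions: TBSOTf, 2,6-lutidine, CH2Cl2, −40 to 0 °C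
Reagents that add atoms: tert-butyldimethylsilyl triflate, CC(C)(C)[Si](C)(C)OS(=O)(=O)C(F)(F)F
Why: Silylation of the neopentyl secondary alcohol with the silyl triflate.

Step 26
Reactants: 34 fully silylated seco compound
Product: 35 C9,C12-diol
Conditions: PPTS, MeOH–CH2Cl2, 0 °C
Reagents that add atoms: none
Why: Acid-catalysed methanolysis is selective for the two TES ethers (primary allylic at C9, secondary allylic at C12) over the TBS and TIPS ethers.

Step 27
Reactants: 35 diol
Product: 37 C9 allylic chloride with free C12 hydroxyl, via allylic mesylate 36 (not isolated)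
Conditions: MsCl, 2,4,6-collidine, LiCl, DMF, 0 °C
Reagents that add atoms: lithium chloride, [Li+].[Cl-]
Why: Selective sulfonylation of the primary allylic alcohol and chloride displacement in the same flask; the hindered secondary C12 hydroxyl does not react.

Step 28
Reactants: 37 chloro alcohol
Product: 38 thirteen-membered C9–O–C12 ether
Conditions: NaH, Bu4NI (cat.), THF, slow addition to 0.002 M, 50 °C
Reagents that add atoms: none
Why: Intramolecular Williamson ether synthesis (SN2 at the primary allylic C9) under high dilution. Iodide catalysis favours substitution over elimination, and attack at C9 is preferred to the vinylogous positions on steric and ring-size grounds.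

Step 29
Reactants: 38 thirteen-membered ether
Product: 39 ten-membered 9-hydroxy 5,7-diene
Conditions: n-BuLi, THF–hexane, −78 to −25 °C; aq. NH4Cl
Reagents that add atoms: none
Why: n-BuLi removes a C9 proton, which is α to oxygen and at the terminus of the C5–C8 diene, to give a lithiated α-alkoxy pentadienyl anion. C9 then bonds to C10 while the C12–O bond breaks and the olefin moves to C11=C12, a concerted [2,3]-Wittig shift through a five-membered envelope transition state; the closest known reaction type is the ring contraction of thirteen-membered diallylic ethers to ten-membered homoallylic alcohols. The ten-membered carbocycle arises by contraction of the existing macrocycle, the new C9–C10 bond spanning the five-centre array, so no separate cyclisation is needed. C10 is controlled by C12: the shift is suprafacial on the allyl unit, so the new bond forms on the face of ring C that the oxygen leaves, and (12S) should give (10S), trans to the C2 branch on C1. C9 is controlled by the envelope: the dienyl group takes the exo position, and with the ring-cis allyl unit this is the syn pathway, placing the C9 oxygen syn to C1 (9S). The step needs deprotonation at C9 and not at C12–H or C16–H2; the tertiary C12–H is less acidic, and the C16 hydrogens sit under the TIPS group next to a poorly coordinating silyl ether oxygen. It also needs the [2,3] shift to outrun the [1,2] shift, which low temperature and the allylic migrating terminus secure.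

Step 30
Reactants: 39 C9 alcohol
Product: 40 C9 acetate
Conditions: Ac2O, DMAP, pyridine, 0 °C
Reagents that add atoms: acetic anhydride, CC(=O)OC(C)=O
Why: Acetylation installs the final C9 group and removes the allylic hydroxyl, which would otherwise direct vanadium to the wrong face of C7=C8.

Step 31
Reactants: 40 acetate
Product: 41 C19 primary alcohol
Conditions: HF·pyridine, pyridine, THF, 0 °C
Reagents that add atoms: none
Why: Buffered fluoride cleaves the single primary TBS ether; the neopentyl secondary TBS ethers and the primary TIPS ether react much more slowly.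

Step 32
Reactants: 41 homoallylic alcohol
Product: 42 (7R,8S)-7,8-epoxide
Conditions: VO(acac)2 (5 mol%), t-BuOOH (in decane), CH2Cl2, 0 °C
Reagents that add atoms: tert-butyl hydroperoxide, CC(C)(C)OO
Why: Hydroxyl-directed vanadium epoxidation of a homoallylic alcohol; the vanadate of C19–OH can reach only C7=C8. A(1,3) strain between C17 and C6 holds H17 in the olefin plane, so the CH2O–V arm lies on one face (anti to the C18 methyl) and should deliver oxygen there. This gives the C8–O bond with the target configuration and a C7–O bond set up for inversion.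

Step 33
Reactants: 42 epoxy alcohol
Product: 44 hydroxy lactone (7S,8S), via epoxy acid 43 (not isolated)
Conditions: TEMPO (cat.), PhI(OAc)2, MeCN–pH 7 buffer, rt; then CSA (cat.), CH2Cl2, 0 °C
Reagents that add atoms: water, O
Why: Oxoammonium (TEMPO) oxidation takes the primary alcohol through the aldehyde hydrate to the acid under near-neutral conditions. Acid catalysis then lets the carboxyl group open the vinyl epoxide at the allylic carbon C7 (5-endo) with inversion, closing the γ-lactone and leaving the tertiary C8 hydroxyl.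

Step 34
Reactants: 44 tris-silyl lactone
Product: 45 C2,C14,C16-triol
Conditions: HF·pyridine, THF, 0 °C to rt
Reagents that add atoms: none
Why: Global desilylation by fluoride under mildly acidic conditions, which the lactone, the acetate and the tertiary alcohol tolerate.

Step 35
Reactants: 45 triol
Product: 46 CNP0277472.2
Conditions: Ac2O, DMAP, pyridine, rt
Reagents that add atoms: acetic anhydride, CC(=O)OC(C)=O
Why: Acetylation of the primary and the two secondary hydroxyls; the tertiary C8 hydroxyl is not acylated under these conditions.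

## Compound list

1 | 2-methoxy-5-methylbenzoic acid | COc1ccc(C)cc1C(=O)O | starting material
2 | (S)-2-(methoxymethyl)pyrrolidine | COC[C@@H]1CCCN1 | starting material
3 | 2-methoxy-5-methylbenzoyl chloride | COc1ccc(C)cc1C(Cl)=O | intermediate
4 | [(2S)-2-(methoxymethyl)pyrrolidin-1-yl](2-methoxy-5-methylphenyl)methanone | COc1ccc(C)cc1C(=O)N1CCC[C@H]1COC | intermediate
5 | [(1R)-2-methoxy-1,5-dimethylcyclohexa-2,5-dien-1-yl][(2S)-2-(methoxymethyl)pyrrolidin-1-yl]methanone | COC1=CCC(C)=C[C@@]1(C)C(=O)N1CCC[C@H]1COC | intermediate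
6 | [(1R)-1,3-dimethyl-6-oxocyclohex-2-en-1-yl][(2S)-2-(methoxymethyl)pyrrolidin-1-yl]methanone | O=C1CCC(C)=C[C@@]1(C)C(=O)N1CCC[C@H]1COC | intermediate
7 | [(1R,6S)-6-hydroxy-1,3-dimethylcyclohex-2-en-1-yl][(2S)-2-(methoxymethyl)pyrrolidin-1-yl]methanone | O[C@H]1CCC(C)=C[C@@]1(C)C(=O)N1CCC[C@H]1COC | intermediate
8 | [(1R,6S)-6-(TBSO)-1,3-dimethylcyclohex-2-en-1-yl][(2S)-2-(methoxymethyl)pyrrolidin-1-yl]methanone | CC(C)(C)[Si](C)(C)O[C@H]1CCC(C)=C[C@@]1(C)C(=O)N1CCC[C@H]1COC | intermediate
9 | [(1R,6S)-6-(TBSO)-1,3-dimethyl-4-oxocyclohex-2-en-1-yl][(2S)-2-(methoxymethyl)pyrrolidin-1-yl]methanone | CC(C)(C)[Si](C)(C)O[C@H]1CC(=O)C(C)=C[C@@]1(C)C(=O)N1CCC[C@H]1COC | intermediate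
10 | [(1R,4S,6S)-6-(TBSO)-4-hydroxy-1,3-dimethylcyclohex-2-en-1-yl][(2S)-2-(methoxymethyl)pyrrolidin-1-yl]methanone | O[C@H]1C[C@H](O[Si](C)(C)C(C)(C)C)[C@@](C)(C=C1C)C(=O)N1CCC[C@H]1COC | intermediate
11 | [(1R,4S,6S)-6-(TBSO)-1,3-dimethyl-4-(TESO)cyclohex-2-en-1-yl][(2S)-2-(methoxymethyl)pyrrolidin-1-yl]methanone | CC[Si](CC)(CC)O[C@H]1C[C@H](O[Si](C)(C)C(C)(C)C)[C@@](C)(C=C1C)C(=O)N1CCC[C@H]1COC | intermediate
12 | [(1S,4S,6S)-6-(TBSO)-1,3-dimethyl-4-(TESO)cyclohex-2-en-1-yl]methanol | CC[Si](CC)(CC)O[C@H]1C[C@H](O[Si](C)(C)C(C)(C)C)[C@@](C)(C=C1C)CO | intermediate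
13 | (1R,4S,6S)-6-(TBSO)-1,3-dimethyl-4-(TESO)cyclohex-2-ene-1-carbaldehyde | CC[Si](CC)(CC)O[C@H]1C[C@H](O[Si](C)(C)C(C)(C)C)[C@@](C)(C=C1C)C=O | intermediate
14 | methyl (S)-3-hydroxy-2-methylpropanoate | C[C@@H](CO)C(=O)OC | starting material
15 | methyl (2S)-3-(TBSO)-2-methylpropanoate | C[C@@H](CO[Si](C)(C)C(C)(C)C)C(=O)OC | intermediate
16 | methyl (4S)-5-(TBSO)-4-methyl-3-oxopentanoate | C[C@@H](CO[Si](C)(C)C(C)(C)C)C(=O)CC(=O)OC | intermediate
17 | methyl (2E,4S)-5-(TBSO)-4-methyl-3-[(trifluoromethanesulfonyl)oxy]pent-2-enoate | C[C@@H](CO[Si](C)(C)C(C)(C)C)/C(OS(=O)(=O)C(F)(F)F)=C\C(=O)OC | intermediate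
18 | methyl (2E,4R)-5-(TBSO)-3-(hydroxymethyl)-4-methylpent-2-enoate | C[C@@H](CO[Si](C)(C)C(C)(C)C)/C(CO)=C\C(=O)OC | intermediate
19 | methyl (2E,4R)-5-(TBSO)-4-methyl-3-[(TESO)methyl]pent-2-enoate | C[C@@H](CO[Si](C)(C)C(C)(C)C)/C(CO[Si](CC)(CC)CC)=C\C(=O)OC | intermediate
20 | (2E,4R)-5-(TBSO)-4-methyl-3-[(TESO)methyl]pent-2-en-1-ol | C[C@@H](CO[Si](C)(C)C(C)(C)C)/C(CO[Si](CC)(CC)CC)=C\CO | intermediate
21 | (2E,4R)-5-(TBSO)-4-methyl-3-[(TESO)methyl]pent-2-enal | C[C@@H](CO[Si](C)(C)C(C)(C)C)/C(CO[Si](CC)(CC)CC)=C\C=O | intermediate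
22 | 2-bromoprop-2-en-1-ol | OCC(Br)=C | starting material
23 | [(2-bromoprop-2-en-1-yl)oxy]tri(propan-2-yl)silane | C=C(Br)CO[Si](C(C)C)(C(C)C)C(C)C | intermediate
24 | [3-(TIPSO)prop-1-en-2-yl]lithium | [Li]C(=C)CO[Si](C(C)C)(C(C)C)C(C)C | intermediate
25 | (4E,6R)-7-(TBSO)-6-methyl-5-[(TESO)methyl]-2-[(TIPSO)methyl]hepta-1,4-dien-3-ol, both C3 epimers | C=C(CO[Si](C(C)C)(C(C)C)C(C)C)C(O)/C=C(CO[Si](CC)(CC)CC)\[C@@H](C)CO[Si](C)(C)C(C)(C)C | intermediate
26 | tributyl({[(4E,6R)-7-(TBSO)-6-methyl-5-[(TESO)methyl]-2-[(TIPSO)methyl]hepta-1,4-dien-3-yl]oxy}methyl)stannane | C=C(CO[Si](C(C)C)(C(C)C)C(C)C)C(OC[Sn](CCCC)(CCCC)CCCC)/C=C(CO[Si](CC)(CC)CC)\[C@@H](C)CO[Si](C)(C)C(C)(C)C | intermediate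
27 | lithiomethyl ether of 25 (lithium in place of the tributylstannyl group of 26) | C=C(CO[Si](C(C)C)(C(C)C)C(C)C)C(OC[Li])/C=C(CO[Si](CC)(CC)CC)\[C@@H](C)CO[Si](C)(C)C(C)(C)C | intermediate
28 | (3E,5E,7R)-8-(TBSO)-7-methyl-6-[(TESO)methyl]-3-[(TIPSO)methyl]octa-3,5-dien-1-ol | OCC/C(CO[Si](C(C)C)(C(C)C)C(C)C)=C\C=C(CO[Si](CC)(CC)CC)/[C@@H](C)CO[Si](C)(C)C(C)(C)C | intermediate
29 | (3E,5E,7R)-8-(TBSO)-1-iodo-7-methyl-6-[(TESO)methyl]-3-[(TIPSO)methyl]octa-3,5-diene | ICC/C(CO[Si](C(C)C)(C(C)C)C(C)C)=C\C=C(CO[Si](CC)(CC)CC)/[C@@H](C)CO[Si](C)(C)C(C)(C)C | intermediate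
30 | 1-lithio analogue of 29 | [Li]CC/C(CO[Si](C(C)C)(C(C)C)C(C)C)=C\C=C(CO[Si](CC)(CC)CC)/[C@@H](C)CO[Si](C)(C)C(C)(C)C | intermediate
31 | (4E,6E,8R)-9-(TBSO)-1-[(1S,4S,6S)-6-(TBSO)-1,3-dimethyl-4-(TESO)cyclohex-2-en-1-yl]-8-methyl-7-[(TESO)methyl]-4-[(TIPSO)methyl]nona-4,6-dien-1-ol, both C1 epimers (chain C1 = skeleton C2) | CC[Si](CC)(CC)O[C@H]1C[C@H](O[Si](C)(C)C(C)(C)C)[C@@](C)(C=C1C)C(O)CC/C(CO[Si](C(C)C)(C(C)C)C(C)C)=C\C=C(CO[Si](CC)(CC)CC)/[C@@H](C)CO[Si](C)(C)C(C)(C)C | intermediate
32 | (4E,6E,8R)-9-(TBSO)-1-[(1R,4S,6S)-6-(TBSO)-1,3-dimethyl-4-(TESO)cyclohex-2-en-1-yl]-8-methyl-7-[(TESO)methyl]-4-[(TIPSO)methyl]nona-4,6-dien-1-one | CC[Si](CC)(CC)O[C@H]1C[C@H](O[Si](C)(C)C(C)(C)C)[C@@](C)(C=C1C)C(=O)CC/C(CO[Si](C(C)C)(C(C)C)C(C)C)=C\C=C(CO[Si](CC)(CC)CC)/[C@@H](C)CO[Si](C)(C)C(C)(C)C | intermediate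
33 | (1S,4E,6E,8R)-9-(TBSO)-1-[(1S,4S,6S)-6-(TBSO)-1,3-dimethyl-4-(TESO)cyclohex-2-en-1-yl]-8-methyl-7-[(TESO)methyl]-4-[(TIPSO)methyl]nona-4,6-dien-1-ol | CC[Si](CC)(CC)O[C@H]1C[C@H](O[Si](C)(C)C(C)(C)C)[C@@](C)(C=C1C)[C@@H](O)CC/C(CO[Si](C(C)C)(C(C)C)C(C)C)=C\C=C(CO[Si](CC)(CC)CC)/[C@@H](C)CO[Si](C)(C)C(C)(C)C | intermediate
34 | 1-O-TBS ether of 33 (skeleton: 1S,2S,12S,14S,17R; 5E,7E) | CC[Si](CC)(CC)O[C@H]1C[C@H](O[Si](C)(C)C(C)(C)C)[C@@](C)(C=C1C)[C@@H](O[Si](C)(C)C(C)(C)C)CC/C(CO[Si](C(C)C)(C(C)C)C(C)C)=C\C=C(CO[Si](CC)(CC)CC)/[C@@H](C)CO[Si](C)(C)C(C)(C)C | intermediate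
35 | (1S,4E,6E,8R)-1,9-bis(TBSO)-1-[(1S,4S,6S)-6-(TBSO)-4-hydroxy-1,3-dimethylcyclohex-2-en-1-yl]-7-(hydroxymethyl)-8-methyl-4-[(TIPSO)methyl]nona-4,6-diene | O[C@H]1C[C@H](O[Si](C)(C)C(C)(C)C)[C@@](C)(C=C1C)[C@@H](O[Si](C)(C)C(C)(C)C)CC/C(CO[Si](C(C)C)(C(C)C)C(C)C)=C\C=C(CO)/[C@@H](C)CO[Si](C)(C)C(C)(C)C | intermediate
36 | methanesulfonate of the primary allylic (C9) hydroxyl of 35 | O[C@H]1C[C@H](O[Si](C)(C)C(C)(C)C)[C@@](C)(C=C1C)[C@@H](O[Si](C)(C)C(C)(C)C)CC/C(CO[Si](C(C)C)(C(C)C)C(C)C)=C\C=C(COS(C)(=O)=O)/[C@@H](C)CO[Si](C)(C)C(C)(C)C | intermediate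
37 | (1S,4E,6E,8R)-1,9-bis(TBSO)-7-(chloromethyl)-1-[(1S,4S,6S)-6-(TBSO)-4-hydroxy-1,3-dimethylcyclohex-2-en-1-yl]-8-methyl-4-[(TIPSO)methyl]nona-4,6-diene | O[C@H]1C[C@H](O[Si](C)(C)C(C)(C)C)[C@@](C)(C=C1C)[C@@H](O[Si](C)(C)C(C)(C)C)CC/C(CO[Si](C(C)C)(C(C)C)C(C)C)=C\C=C(CCl)/[C@@H](C)CO[Si](C)(C)C(C)(C)C | intermediate
38 | thirteen-membered ether (ring: C1–C9, O, C12, C11, C10; ring C closed through C13, C14): (1S,2S,12S,14S,17R; 5E,7E) 2,14,19-tris(TBSO)-16-(TIPSO) C9–O–C12 dienyl allyl ether | CC(C)[Si](C(C)C)(C(C)C)OC/C1=C/C=C(\[C@@H](C)CO[Si](C)(C)C(C)(C)C)CO[C@H]2C[C@H](O[Si](C)(C)C(C)(C)C)[C@@](C)(C=C2C)[C@@H](O[Si](C)(C)C(C)(C)C)CC1 | intermediate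
39 | (1S,2S,9S,10S,14S,17R; 5E,7E)-2,14,19-tris(TBSO)-16-(TIPSO)briara-5,7,11-trien-9-ol (ten-membered ring, no lactone) | CC(C)[Si](C(C)C)(C(C)C)OC/C1=C/C=C(\[C@@H](C)CO[Si](C)(C)C(C)(C)C)[C@@H](O)[C@H]2C(C)=CC[C@H](O[Si](C)(C)C(C)(C)C)[C@]2(C)[C@@H](O[Si](C)(C)C(C)(C)C)CC1 | intermediate
40 | 9-acetate of 39 | CC(C)[Si](C(C)C)(C(C)C)OC/C1=C/C=C(\[C@@H](C)CO[Si](C)(C)C(C)(C)C)[C@@H](OC(C)=O)[C@H]2C(C)=CC[C@H](O[Si](C)(C)C(C)(C)C)[C@]2(C)[C@@H](O[Si](C)(C)C(C)(C)C)CC1 | intermediate
41 | 19-alcohol: 40 without the C19 TBS group | CC(C)[Si](C(C)C)(C(C)C)OC/C1=C/C=C(\[C@@H](C)CO)[C@@H](OC(C)=O)[C@H]2C(C)=CC[C@H](O[Si](C)(C)C(C)(C)C)[C@]2(C)[C@@H](O[Si](C)(C)C(C)(C)C)CC1 | intermediate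
42 | (7R,8S)-7,8-epoxide of 41 (1S,2S,9S,10S,14S,17S by the CIP rules) | CC(C)[Si](C(C)C)(C(C)C)OC/C1=C/[C@H]3O[C@]3([C@@H](C)CO)[C@@H](OC(C)=O)[C@H]2C(C)=CC[C@H](O[Si](C)(C)C(C)(C)C)[C@]2(C)[C@@H](O[Si](C)(C)C(C)(C)C)CC1 | intermediate
43 | C19 carboxylic acid of 42 (7R,8S,17R) | CC(C)[Si](C(C)C)(C(C)C)OC/C1=C/[C@H]3O[C@]3([C@@H](C)C(=O)O)[C@@H](OC(C)=O)[C@H]2C(C)=CC[C@H](O[Si](C)(C)C(C)(C)C)[C@]2(C)[C@@H](O[Si](C)(C)C(C)(C)C)CC1 | intermediate
44 | (1S,2S,7S,8S,9S,10S,14S,17R)-9-acetoxy-8-hydroxy-2,14-bis(TBSO)-16-(TIPSO)briara-5,11-dien-19,7-olide | CC(C)[Si](C(C)C)(C(C)C)OC/C1=C/[C@@H]2OC(=O)[C@H](C)[C@@]2(O)[C@@H](OC(C)=O)[C@H]2C(C)=CC[C@H](O[Si](C)(C)C(C)(C)C)[C@]2(C)[C@@H](O[Si](C)(C)C(C)(C)C)CC1 | intermediate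
45 | (1S,2S,7S,8S,9S,10S,14S,17R)-9-acetoxy-2,8,14,16-tetrahydroxybriara-5,11-dien-19,7-olide | OC/C1=C/[C@@H]2OC(=O)[C@H](C)[C@@]2(O)[C@@H](OC(C)=O)[C@H]2C(C)=CC[C@H](O)[C@]2(C)[C@@H](O)CC1 | intermediate
46 | CNP0277472.2, (1S,2S,7S,8S,9S,10S,14S,17R)-2,9,14,16-tetraacetoxy-8-hydroxybriara-5,11-dien-19,7-olide | CC(=O)OC/C1=C/[C@@H]2OC(=O)[C@H](C)[C@@]2(O)[C@@H](OC(C)=O)[C@H]2C(C)=CC[C@H](OC(C)=O)[C@]2(C)[C@@H](OC(C)=O)CC1 | target

## Step count and least certain steps

Total: 35 steps. Longest linear sequence: 25 steps (from 14 through steps 10–16 and 18–35 to 46).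

**Step 29 (key step).** The most likely failure is insufficient syn selectivity at C9, if the dienyl group takes the endo position of the envelope, together with some [1,2]-shift on warming. Fallback, setting out from 38 and returning at 39: the rearrangement is run as before and the C9 epimer of 39 F1 is taken on. A Mitsunobu reaction (4-nitrobenzoic acid, PPh3, diisopropyl azodicarboxylate) inverts C9 to give the (9S)-4-nitrobenzoate F2, and methanolysis (K2CO3, MeOH) gives 39.

**Step 32 (with step 33).** The most likely failure is poor facial selectivity. The face of C7=C8 chosen by C17 must also be the face that the ten-membered ring leaves open, since a trans olefin in such a ring is attacked only from outside. If the ring exposes the other face, the oxygen arrives there or the reaction stalls. In step 33 the carboxyl group must then reach C7 from the ring side, where SN1 scrambling or participation of the C9 acetate at C8 can compete. Fallback, setting out from 39 and returning at 44, which uses the opposite face on purpose: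
- C9-hydroxyl-directed epoxidation (VO(acac)2, t-BuOOH), erythro-selective and from the outer face, gives the diastereomeric 7,8-epoxy-9-ol F3.
- Acetylation gives the epoxy acetate F4.
- BF3·OEt2 and then water open the epoxide at the tertiary C8 through the neighbouring acetate (dioxolanylium ion). This inverts C8 and leaves the C7 oxygen in place, giving the 7,8-diol 9-acetate F5.
- Buffered HF·pyridine removes the C19 silyl group to give the triol F6.
- TEMPO/PhI(OAc)2 oxidative lactonisation of the C19/C7 1,4-diol closes the lactone with retention at C7 and gives 44.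

**Step 28.** The most likely failure is intermolecular etherification (oligomers), or loss of the allylic chloride by elimination or vinylogous substitution before the ring closes. Fallback, setting out from 35 and returning at 38: the primary allylic hydroxyl is converted into the methyl carbonate F7 (ClCO2Me, pyridine, 0 °C). The ring is then closed by allylic etherification with zerovalent palladium (Pd2(dba)3, dppb, THF, high dilution), the C12 hydroxyl attacking the primary terminus of the π-allyl complex.

**Step 22.** The most likely failure is cyclisation of the homoallyllithium onto the diene (cyclopropylcarbinyl pathway) or its quenching by proton transfer before it adds. Fallback, setting out from 29 and returning at 32: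
- PhSO2Na in DMF gives the sulfone F8.
- Its α-lithio derivative (n-BuLi, THF, −78 °C), a stabilised anion that cannot cyclise, adds to 13 to give the β-hydroxy sulfone F9.
- Dess–Martin oxidation gives the β-keto sulfone F10.
- SmI2 in THF–MeOH removes the sulfonyl group to give ketone 32.

**Step 5.** The most likely failure is oxidation at the C–H bonds next to the amide nitrogen or at the C20 methyl in competition with C12. Fallback, setting out from 8 and returning at 9: an ene/[2,3] oxidation (cat. SeO2, t-BuOOH, CH2Cl2) hydroxylates the ring allylic position to give the C12 alcohol F11 as an epimer mixture, and Dess–Martin oxidation gives 9.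

## Further compounds

F1 | step 29 | C9 epimer of 39 (9R) | CC(C)[Si](C(C)C)(C(C)C)OC/C1=C/C=C(\[C@@H](C)CO[Si](C)(C)C(C)(C)C)[C@H](O)[C@H]2C(C)=CC[C@H](O[Si](C)(C)C(C)(C)C)[C@]2(C)[C@@H](O[Si](C)(C)C(C)(C)C)CC1
F2 | step 29 | 4-nitrobenzoate of 39 (9S) | CC(C)[Si](C(C)C)(C(C)C)OC/C1=C/C=C(\[C@@H](C)CO[Si](C)(C)C(C)(C)C)[C@@H](OC(=O)c3ccc(cc3)[N+](=O)[O-])[C@H]2C(C)=CC[C@H](O[Si](C)(C)C(C)(C)C)[C@]2(C)[C@@H](O[Si](C)(C)C(C)(C)C)CC1
F3 | step 32 | 7,8-epoxide of 39 on the face opposite to that of 42, free 9-hydroxyl, C19 TBS ether | CC(C)[Si](C(C)C)(C(C)C)OC/C1=C/[C@@H]3O[C@@]3([C@@H](C)CO[Si](C)(C)C(C)(C)C)[C@@H](O)[C@H]2C(C)=CC[C@H](O[Si](C)(C)C(C)(C)C)[C@]2(C)[C@@H](O[Si](C)(C)C(C)(C)C)CC1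
F4 | step 32 | 9-acetate of F3 | CC(C)[Si](C(C)C)(C(C)C)OC/C1=C/[C@@H]3O[C@@]3([C@@H](C)CO[Si](C)(C)C(C)(C)C)[C@@H](OC(C)=O)[C@H]2C(C)=CC[C@H](O[Si](C)(C)C(C)(C)C)[C@]2(C)[C@@H](O[Si](C)(C)C(C)(C)C)CC1
F5 | step 32 | (7S,8S)-7,8-diol 9-acetate with C19 TBS ether | CC(C)[Si](C(C)C)(C(C)C)OC/C1=C/[C@H](O)[C@@](O)([C@@H](C)CO[Si](C)(C)C(C)(C)C)[C@@H](OC(C)=O)[C@H]2C(C)=CC[C@H](O[Si](C)(C)C(C)(C)C)[C@]2(C)[C@@H](O[Si](C)(C)C(C)(C)C)CC1
F6 | step 32 | (7S,8S)-7,8,19-triol 9-acetate | CC(C)[Si](C(C)C)(C(C)C)OC/C1=C/[C@H](O)[C@@](O)([C@@H](C)CO)[C@@H](OC(C)=O)[C@H]2C(C)=CC[C@H](O[Si](C)(C)C(C)(C)C)[C@]2(C)[C@@H](O[Si](C)(C)C(C)(C)C)CC1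
F7 | step 28 | methyl carbonate of the primary allylic (C9) hydroxyl of 35 | O[C@H]1C[C@H](O[Si](C)(C)C(C)(C)C)[C@@](C)(C=C1C)[C@@H](O[Si](C)(C)C(C)(C)C)CC/C(CO[Si](C(C)C)(C(C)C)C(C)C)=C\C=C(COC(=O)OC)/[C@@H](C)CO[Si](C)(C)C(C)(C)C
F8 | step 22 | phenyl sulfone from 29 (PhSO2 in place of iodine) | O=S(=O)(c1ccccc1)CC/C(CO[Si](C(C)C)(C(C)C)C(C)C)=C\C=C(CO[Si](CC)(CC)CC)/[C@@H](C)CO[Si](C)(C)C(C)(C)C
F9 | step 22 | β-hydroxy sulfone (C2 carbinol, C3 phenylsulfonyl; epimer mixture) | CC[Si](CC)(CC)O[C@H]1C[C@H](O[Si](C)(C)C(C)(C)C)[C@@](C)(C=C1C)C(O)C(C/C(CO[Si](C(C)C)(C(C)C)C(C)C)=C\C=C(CO[Si](CC)(CC)CC)/[C@@H](C)CO[Si](C)(C)C(C)(C)C)S(=O)(=O)c1ccccc1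
F10 | step 22 | β-keto sulfone (C2 ketone, C3 phenylsulfonyl) | CC[Si](CC)(CC)O[C@H]1C[C@H](O[Si](C)(C)C(C)(C)C)[C@@](C)(C=C1C)C(=O)C(C/C(CO[Si](C(C)C)(C(C)C)C(C)C)=C\C=C(CO[Si](CC)(CC)CC)/[C@@H](C)CO[Si](C)(C)C(C)(C)C)S(=O)(=O)c1ccccc1
F11 | step 5 | C12 alcohol from 8, mixture of C12 epimers | OC1C[C@H](O[Si](C)(C)C(C)(C)C)[C@@](C)(C=C1C)C(=O)N1CCC[C@H]1COC
A1 | alternative 1 | C8 triethylsilyl ether of 46 | CC(=O)OC/C1=C/[C@@H]2OC(=O)[C@H](C)[C@@]2(O[Si](CC)(CC)CC)[C@@H](OC(C)=O)[C@H]2C(C)=CC[C@H](OC(C)=O)[C@]2(C)[C@@H](OC(C)=O)CC1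
A2 | alternative 2 | ten-membered 2,7-dione with C4=C5 olefin | C/C1=C/CC(=O)[C@@]2(C)[C@@H](O[Si](C)(C)C(C)(C)C)CC=C(C)[C@@H]2[C@H](O[Si](C)(C)C(C)(C)C)CC(=O)C1
A3 | alternative 3 | ten-membered C2 ketone with C5=C6 olefin and C7,C8 acetonide | CC(C)(C)[Si](C)(C)OC/C1=C/[C@@H]2OC(C)(C)O[C@]2([C@@H](C)CO[Si](C)(C)C(C)(C)C)[C@@H](O[Si](C)(C)C(C)(C)C)[C@H]2C(C)=CC[C@H](O[Si](C)(C)C(C)(C)C)[C@]2(C)C(=O)CC1
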